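## Analysis of the target

Gnetucleistol F (34) is a stilbenoid neolignan built on a 2,3-dihydrobenzofuran: benzo ring A is fused to dihydrofuran ring B. C2 carries a 4-hydroxy-3,5-dimethoxyphenyl group (ring C), C3 a hydroxymethyl group, C7 a methoxy group and C5 an (E)-2-(3,5-dihydroxyphenyl)ethenyl arm (ring D). The only stereocentres are C2 (R) and C3 (S); they are neighbours on ring B with their substituents trans, which is also the more stable arrangement. The sensitive features are the three phenols, the electron-rich E-stilbene (no late hydrogenation, no strong acid, light-sensitive) and the C2–O1 bond. That bond is a 4-oxybenzyl aryl ether: strong acid ionises it, and base can open it through a quinone methide once the ring-C phenol is free. The difficulty is to combine secure absolute control of the C2/C3 pair with a ring A that has a 1,2,3,5 pattern of four different substituents, and to finish without harming the alkene or the benzylic ether. Ring A has oxygen on the adjacent carbons C7a (O1) and C7, hydrogen at C4 and C6, and its only carbon substituent at C5. This is the pattern formed when a vinylketene whose vinyl group is the O–CH=C enol ether of a 4,5-dihydrofuran (the future O1–C7a=C3a) is annulated with a terminal ynol ether. The ketene carbon becomes C7 with its oxygen, the alkyne CH becomes C6, and the alkyne C–O carbon becomes C5, where oxygen is later exchanged for carbon.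

## Retrosynthetic reasoning

Target 34 is traced to tetraacetate 33 by cutting four O–acyl bonds. Carrying all four hydroxyls as acetates means the last step is a mild transesterification, with no reduction or Lewis acid once the stilbene exists.

Tetraacetate 33 is cut at the bond between C5 of ring A and the alkene carbon, giving aryl triflate 31 and styrene 32. A Heck coupling forms this bond with E geometry, the ring-D half is a simple styrene, and ring A needs only a sulfonate at C5. Cutting the C=C bond instead would require a C5 aldehyde and extra redox steps.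

Triflate 31 goes back through 30, 29, 28 and 27 to phenol 26 by functional-group changes whose order is forced. The ring-C benzyl ether must leave by hydrogenolysis before any alkene is present (31 from 30 from 29). The triflate comes from the C5 phenol (29 from 28). That phenol is released from its silyl ether only after the C7 hydroxyl, the one free phenol of 26, has been methylated (28 from 27 from 26).

Phenol 26 is the product of the key disconnection. Ring A is removed by cutting C3a–C4, C4–C5, C6–C7 and C7–C7a, which leaves diazoketone 17 and siloxyalkyne 21. This cut takes away the whole tetrasubstituted arene and leaves a small chiral dihydrofuran that already holds both stereocentres. The forward reaction must generate the vinylketene, add the alkyne in one orientation and close onto the enol-ether carbon; the stereocentres are spectators.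

Siloxyalkyne 21 is traced to the C-silylated ynol ether 20 and then to alkyne 18. The ynol oxygen comes from oxidation of an acetylide. The silyl group on carbon is a temporary cap that steers the bulky silyl electrophile to oxygen.

Diazoketone 17 is cut at the bond between the carbonyl and the diazo carbon, giving acid 15. The carboxyl carbon is in turn disconnected from the nucleophilic β-carbon of enol ether 13, through trihalomethyl ketone 14 as a masked carboxyl group. This is the one position at which an enol ether takes an acyl group without a catalyst.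

Enol ether 13 comes from lactol 11 by dehydration, and 11 from the terminal alkene of 9 by oxidative cleavage. The O1–C bond of the lactol forms by itself once the aldehyde is free, so only the C=C bond is cut.

Silyl ether 9 is diol 8 with its primary hydroxyl protected, and 8 is the reduction product of aldol 7. Cutting the bond between the two stereocentres of 7 gives imide 5 and aldehyde 2. An auxiliary-controlled syn aldol sets both centres in one step. The syn relationship becomes trans once the homoallylic carbon and the carbinol oxygen are joined in a ring, and the (R)-auxiliary gives the (2R,3S) series.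

Imide 5 is assembled from auxiliary 3 and acid chloride 4, and aldehyde 2 from phenol 1 by O-benzylation.

## Alternatives that were turned down

Alternative 1: Ring B is traced to the six-membered ring of flavanone A1, and the C3–C3a bond to a 1,2-shift of the ring-A carbon from the carbonyl carbon to C3. In the forward step, PhI(OAc)2 in acidic HC(OMe)3 attacks the enol ether of A1 at C3 with hypervalent iodine. The ring-A carbon then migrates as the iodoarene leaves, and the former carbonyl carbon becomes the ester of A2.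
- For: ring A is bought complete, with bromine at C5 and methoxy at C7. The trans ester is the expected product and reduces directly to the hydroxymethyl group. The bromide is a Heck handle with no extra steps. On step count this route is stronger than the chosen one.
- Against: the single stereocentre of A1 lies β to a ketone in an aryl ether, so retro-oxa-Michael ring opening under the acidic conditions of the rearrangement, or under any base, can racemise it. Making A1 as one enantiomer is itself a separate problem. Migration of ring C from C2 to C3 competes with ring contraction under the same oxidant. The mesylate on ring C lowers its migratory aptitude, but the two flanking methoxy groups keep it electron-rich, while ring A is deactivated by bromine. The aryl mesylate must finally be cleaved under strongly nucleophilic conditions next to the base-sensitive C2–O1 bond.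
- Comparison: the chosen strategy is longer, but both stereocentres come from an auxiliary aldol, are never epimerisable afterwards, and no migration selectivity is needed.

Alternative 2: Rings A and B are removed together by cutting C3a–C7a, C4–C5 and C6–C7. This leads to diyne A3, in which a C-silylated ynol ether and a terminal alkyne are tethered through O1–C2–C3, and to alkyne A4. In the forward step a monovalent rhodium catalyst such as RhCl(PPh3)3 would join the three alkynes in a (2+2+2) cycloaddition to A5.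
- For: it is the most convergent plan, closing two rings and three bonds at once, and the C5 carbon arrives as a masked aldehyde ready for olefination. On convergence it is stronger than the chosen route.
- Against: the orientation of A4 (acetal at C5 or C6) is steered only by the bulk of the silyl group, with no electronic bias. C7 ends as C–SiEt3, not C–O, and Tamao–Fleming-type oxidation of an unactivated aryl triethylsilane next to the ring oxygen is unreliable, so the oxygen pattern that defines ring A would still be missing. A3 is a secondary benzylic alkynyl ether, a class that undergoes (3,3) sigmatropic rearrangement on gentle warming. A4 can also oligomerise with itself.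
- Comparison: the chosen annulation has regiochemistry fixed by alkyne polarity and delivers both ring-A oxygens directly, one free for methylation and one as a future leaving group.

Alternative 3: Ring B is cut at C2–C3 and O1–C2, giving sulfonyl phenol A6 as an ortho-quinone methide precursor and the chiral benzylic sulfonium salt A7. A7 is drawn with one arbitrary C2-symmetric sulfide, whose sense of induction is not established. In the forward step base expels sulfinate from A6. The ylide of A7 adds to the exocyclic carbon of the quinone methide, and the phenoxide displaces the sulfide to close ring B, giving A8.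
- For: it is the shortest plan. Ring A is bought, the trans relationship follows from the anti betaine, the bromide is in place, and A8 is a few steps from the target. It also needs no photochemistry. On step economy it is clearly stronger.
- Against: the absolute configuration rests on a chiral sulfide controlling a semi-stabilised benzylic ylide. Betaine formation from such ylides is reversible, which erodes enantioselectivity, and this control is untested for a quinone methide carrying a CH2O-silyl substituent. That quinone methide has hydrogens on the substituent and can lose its identity by a 1,5-hydrogen shift before the ylide arrives. A stoichiometric chiral sulfide is needed.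
- Comparison: the chosen strategy gives secure relative and absolute configuration from aldehyde 2 by an auxiliary aldol, with diastereomers separable early, which matters most for a single-enantiomer target.

Key step: step 13

Assumption: (triisopropylsilyloxy)acetylene 21 is not treated as a stock chemical and is made in steps 11 and 12; the ring-C phenol is carried as a benzyl ether and the primary alcohol as a tert-butyldimethylsilyl ether.

## Route

Step 1
Reactants: 1 syringaldehyde
Product: 2 4-(benzyloxy)-3,5-dimethoxybenzaldehyde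
Conditions: BnBr, K2CO3, DMF, 60 °C
Reagents that add atoms: benzyl bromide, BrCc1ccccc1
Why: Williamson etherification of the phenoxide; the benzyl ether withstands every step up to the triflate stage and can then be removed by hydrogenolysis while no alkene is present.

Step 2
Reactants: 3 (R)-4-benzyl-1,3-oxazolidin-2-one; 4 pent-4-enoyl chloride
Product: 5 (R)-4-benzyl-3-(pent-4-enoyl)-1,3-oxazolidin-2-one
Conditions: n-BuLi, THF, −78 °C; then 4, −78 → 0 °C
Reagents that add atoms: none
Why: N-acylation of the lithiated oxazolidinone with an acid chloride, the standard entry to Evans imides; no stereocentre is formed.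

Step 3
Reactants: 5 (R)-4-benzyl-3-(pent-4-enoyl)-1,3-oxazolidin-2-one; 2 4-(benzyloxy)-3,5-dimethoxybenzaldehyde
Product: 7 (R)-4-benzyl-3-{(2R)-2-[(R)-[4-(benzyloxy)-3,5-dimethoxyphenyl](hydroxy)methyl]pent-4-enoyl}-1,3-oxazolidin-2-one, via boron enolate 6 (not isolated)
Conditions: Bu2BOTf, i-Pr2NEt, CH2Cl2, −78 → 0 °C; 2, −78 → 0 °C; then H2O2, MeOH, pH 7 buffer, 0 °C
Reagents that add atoms: none
Why: Evans syn aldol: the Z-boron enolate 6 reacts through a Zimmerman–Traxler chair on the face away from the benzyl group of the (R)-auxiliary, which should set both new centres as (2R,3R); this syn pair becomes the trans C2/C3 pair once the homoallylic carbon and the carbinol oxygen are tied into a ring.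

Step 4
Reactants: 7 (R)-4-benzyl-3-{(2R)-2-[(R)-[4-(benzyloxy)-3,5-dimethoxyphenyl](hydroxy)methyl]pent-4-enoyl}-1,3-oxazolidin-2-one
Product: 8 (1R,2S)-1-[4-(benzyloxy)-3,5-dimethoxyphenyl]-2-(prop-2-en-1-yl)propane-1,3-diol
Conditions: LiBH4, MeOH (1 equiv), THF, 0 °C
Reagents that add atoms: none
Why: Reductive cleavage of the imide gives the primary alcohol without touching the benzylic centre and returns auxiliary 3; the descriptor of the former α-carbon changes to S only because the CIP ranking changes.

Step 5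
Reactants: 8 (1R,2S)-1-[4-(benzyloxy)-3,5-dimethoxyphenyl]-2-(prop-2-en-1-yl)propane-1,3-diol
Product: 9 (1R,2S)-1-[4-(benzyloxy)-3,5-dimethoxyphenyl]-2-{[(tert-butyldimethylsilyl)oxy]methyl}pent-4-en-1-ol
Conditions: TBSCl, imidazole, CH2Cl2, 0 °C
Reagents that add atoms: tert-butyldimethylsilyl chloride, CC(C)(C)[Si](C)(C)Cl
Why: Silylation of a 1,3-diol is selective for the primary hydroxyl on steric grounds, leaving the benzylic hydroxyl free to become the ring oxygen O1.

Step 6
Reactants: 9 (1R,2S)-1-[4-(benzyloxy)-3,5-dimethoxyphenyl]-2-{[(tert-butyldimethylsilyl)oxy]methyl}pent-4-en-1-ol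
Product: 11 (4S,5R)-5-[4-(benzyloxy)-3,5-dimethoxyphenyl]-4-{[(tert-butyldimethylsilyl)oxy]methyl}oxolan-2-ol (both anomers), via hydroxy aldehyde 10 (not isolated)
Conditions: OsO4 (2 mol %), NaIO4, 2,6-lutidine, 1,4-dioxane/H2O, rt
Reagents that add atoms: sodium periodate, [Na+].[O-]I(=O)(=O)=O (oxygen source, delivered through catalytic OsO4, O=[Os](=O)(=O)=O)
Why: Lemieux–Johnson cleavage of the terminal alkene (preferred to ozone to spare the trialkoxyarene and the benzyl ether) gives aldehyde 10, which is trapped at once by the benzylic hydroxyl as the five-membered lactol; the anomeric centre is a mixture and is removed in step 7.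

Step 7
Reactants: 11 (4S,5R)-5-[4-(benzyloxy)-3,5-dimethoxyphenyl]-4-{[(tert-butyldimethylsilyl)oxy]methyl}oxolan-2-ol
Product: 13 (2R,3S)-2-[4-(benzyloxy)-3,5-dimethoxyphenyl]-3-{[(tert-butyldimethylsilyl)oxy]methyl}-2,3-dihydrofuran, via lactol mesylate 12 (not isolated)
Conditions: MsCl, Et3N, THF, −40 → 65 °C
Reagents that add atoms: none
Why: Sulfonylation of the lactol followed by base-induced elimination is the established route from 2-hydroxytetrahydrofurans to 2,3-dihydrofurans; no base-labile stereocentre is present and the acid-sensitive enol ether stays in amine-buffered medium.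

Step 8
Reactants: 13 (2R,3S)-2-[4-(benzyloxy)-3,5-dimethoxyphenyl]-3-{[(tert-butyldimethylsilyl)oxy]methyl}-2,3-dihydrofuran
Product: 14 1-[(4S,5R)-5-[4-(benzyloxy)-3,5-dimethoxyphenyl]-4-{[(tert-butyldimethylsilyl)oxy]methyl}-4,5-dihydrofuran-3-yl]-2,2,2-trichloroethan-1-one
Conditions: Cl3CCOCl, pyridine, CH2Cl2, 0 °C → rt
Reagents that add atoms: trichloroacetyl chloride, ClC(=O)C(Cl)(Cl)Cl
Why: The β-carbon of the enol ether is acylated by the highly electrophilic acid chloride and pyridine removes the proton from the resulting oxocarbenium ion (acylation of enol ethers with trichloroacetyl chloride); it is the only nucleophilic carbon, and the neighbouring C4–H is not acidic because its anion would not be conjugated with the carbonyl.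

Step 9
Reactants: 14 1-[(4S,5R)-5-[4-(benzyloxy)-3,5-dimethoxyphenyl]-4-{[(tert-butyldimethylsilyl)oxy]methyl}-4,5-dihydrofuran-3-yl]-2,2,2-trichloroethan-1-one
Product: 15 (4S,5R)-5-[4-(benzyloxy)-3,5-dimethoxyphenyl]-4-{[(tert-butyldimethylsilyl)oxy]methyl}-4,5-dihydrofuran-3-carboxylic acid
Conditions: LiOH, THF/H2O, 0 °C → rt; then 1 M HCl to pH 4, 0 °C
Reagents that add atoms: lithium hydroxide, [Li+].[OH-]
Why: Haloform-type cleavage: hydroxide adds to the trichloromethyl ketone and expels the trichloromethyl anion, which should be much faster than conjugate attack on the vinylogous ester; mild acidification gives the stable β-alkoxyacrylic acid.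

Step 10
Reactants: 15 (4S,5R)-5-[4-(benzyloxy)-3,5-dimethoxyphenyl]-4-{[(tert-butyldimethylsilyl)oxy]methyl}-4,5-dihydrofuran-3-carboxylic acid
Product: 17 2-diazo-1-[(4S,5R)-5-[4-(benzyloxy)-3,5-dimethoxyphenyl]-4-{[(tert-butyldimethylsilyl)oxy]methyl}-4,5-dihydrofuran-3-yl]ethan-1-one, via acid chloride 16 (not isolated)
Conditions: 1-chloro-N,N,2-trimethylprop-1-en-1-amine, CH2Cl2, 0 °C; then CH2N2 (3 equiv), Et2O, 0 °C
Reagents that add atoms: diazomethane, C=[N+]=[N-]
Why: The α-chloroenamine converts the acid into acid chloride 16 without releasing HCl, and acylation of diazomethane (first stage of an Arndt–Eistert sequence) gives the diazoketone; the push–pull, trisubstituted ring alkene is a poor dipolarophile, so pyrazoline formation should be minor.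

Step 11
Reactants: 18 ethynyltrimethylsilane
Product: 20 triisopropyl{[(trimethylsilyl)ethynyl]oxy}silane, via lithium ynolate 19 (not isolated)
Conditions: n-BuLi, THF, −78 °C; t-BuOOLi (from t-BuOOH and LiN(SiMe3)2), −78 → 0 °C; then TIPSOTf, −78 → 0 °C
Reagents that add atoms: tert-butyl hydroperoxide, CC(C)(C)OO; triisopropylsilyl trifluoromethanesulfonate, CC(C)[Si](OS(=O)(=O)C(F)(F)F)(C(C)C)C(C)C
Why: Lithium acetylides are oxidised by lithium tert-butyl peroxide to lithium ynolates, and a triisopropylsilyl electrophile silylates ynolates on oxygen when the carbon terminus is hindered, here by the trimethylsilyl group, which is why the C-silylated alkyne is used in place of acetylene itself.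

Step 12
Reactants: 20 triisopropyl{[(trimethylsilyl)ethynyl]oxy}silane
Product: 21 (ethynyloxy)triisopropylsilane [(triisopropylsilyloxy)acetylene]
Conditions: K2CO3 (cat.), MeOH, 0 °C
Reagents that add atoms: none
Why: Base-catalysed methanolysis of an alkynyl–SiMe3 bond is a standard deprotection; the small silyl group on sp carbon is attacked far faster than the triisopropylsilyl group on oxygen, and the product is used without delay.

Step 13
Reactants: 17 2-diazo-1-[(4S,5R)-5-[4-(benzyloxy)-3,5-dimethoxyphenyl]-4-{[(tert-butyldimethylsilyl)oxy]methyl}-4,5-dihydrofuran-3-yl]ethan-1-one; 21 (ethynyloxy)triisopropylsilane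
Product: 26 (2R,3S)-2-[4-(benzyloxy)-3,5-dimethoxyphenyl]-3-{[(tert-butyldimethylsilyl)oxy]methyl}-5-[(triisopropylsilyl)oxy]-2,3-dihydro-1-benzofuran-7-ol, via vinylketene 22 (not isolated), via cyclobutenone 23 (not isolated), via dienylketene 24 (not isolated), via cyclohexadienone 25 (not isolated)
Conditions: 21 (2.5 equiv), degassed ClCH2CH2Cl, hν (medium-pressure Hg lamp, Pyrex filter), rt; then excess 21 removed and 80 °C
Reagents that add atoms: none
Why: Light expels N2 from 17 and the dihydrofuranyl carbon migrates to the carbene carbon (photo-Wolff rearrangement, new bond C3a–C4), giving vinylketene 22 whose vinyl unit is the ring enol ether. The electron-rich alkyne 21 adds across the ketene C=C in a polar (2+2) cycloaddition to cyclobutenone 23 (bonds C6–C7 and C4–C5); heating opens 23 by four-electron electrocyclic ring opening to dienylketene 24, and the isomer with the dihydrofuranyl group turned inward closes by thermal six-electron disrotatory electrocyclisation onto the enol-ether carbon (bond C7–C7a) to 25, which tautomerises to the phenol, while the outward isomer can only revert to 23. The closest known reaction type is the photochemical Danheiser benzannulation of α,β-unsaturated and heteroaryl diazoketones with siloxyalkynes, applied here to a β-alkoxy enone diazoketone. The only ring closed is benzo ring A, by 6π-electrocyclisation followed by aromatisation. No stereocentre is created: the sp3 centre at C7a in 25 disappears on enolisation, and C2 and C3 of the product are C5 and C4 of 17, which lie outside the reacting π-system and carry no acidic hydrogen. The selectivity needed is regiochemical and is secured by the polarisation of 21: its terminal CH carbon is the nucleophilic end and bonds to the electrophilic ketene carbon, so the silyloxy carbon becomes C5 and the ketene oxygen ends at C7 next to O1. The Pyrex filter keeps short-wavelength light from the benzyl and trialkoxyaryl chromophores, and removal of excess 21 before heating should prevent ketene-type by-products from acylating the new phenol.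

Step 14
Reactants: 26 (2R,3S)-2-[4-(benzyloxy)-3,5-dimethoxyphenyl]-3-{[(tert-butyldimethylsilyl)oxy]methyl}-5-[(triisopropylsilyl)oxy]-2,3-dihydro-1-benzofuran-7-ol
Product: 27 {[(2R,3S)-2-[4-(benzyloxy)-3,5-dimethoxyphenyl]-7-methoxy-5-[(triisopropylsilyl)oxy]-2,3-dihydro-1-benzofuran-3-yl]methoxy}(tert-butyl)dimethylsilane
Conditions: MeI, K2CO3, acetone, 40 °C
Reagents that add atoms: iodomethane, CI
Why: The only free hydroxyl of 26 is the C7 phenol, so Williamson methylation needs no selectivity; carbonate in acetone leaves the aryl and alkyl silyl ethers intact.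

Step 15
Reactants: 27 {[(2R,3S)-2-[4-(benzyloxy)-3,5-dimethoxyphenyl]-7-methoxy-5-[(triisopropylsilyl)oxy]-2,3-dihydro-1-benzofuran-3-yl]methoxy}(tert-butyl)dimethylsilane
Product: 28 (2R,3S)-2-[4-(benzyloxy)-3,5-dimethoxyphenyl]-3-(hydroxymethyl)-7-methoxy-2,3-dihydro-1-benzofuran-5-ol
Conditions: TBAF (3 equiv), THF, 0 °C → rt, argon; then aq. NH4Cl
Reagents that add atoms: none
Why: Fluoride cleaves the aryl triisopropylsilyl ether and the primary tert-butyldimethylsilyl ether in one operation through Si–F bond formation, exposing the C5 phenol and the primary alcohol.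

Step 16
Reactants: 28 (2R,3S)-2-[4-(benzyloxy)-3,5-dimethoxyphenyl]-3-(hydroxymethyl)-7-methoxy-2,3-dihydro-1-benzofuran-5-ol
Product: 29 (2R,3S)-2-[4-(benzyloxy)-3,5-dimethoxyphenyl]-3-(hydroxymethyl)-7-methoxy-2,3-dihydro-1-benzofuran-5-yl trifluoromethanesulfonate
Conditions: PhNTf2, Et3N, CH2Cl2, 0 °C → rt
Reagents that add atoms: N-phenylbis(trifluoromethanesulfonimide), O=S(=O)(N(c1ccccc1)S(=O)(=O)C(F)(F)F)C(F)(F)F
Why: N-Phenyltriflimide with an amine base sulfonylates phenols but not aliphatic alcohols, so only the C5 phenol becomes the triflate needed for cross-coupling.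

Step 17
Reactants: 29 (2R,3S)-2-[4-(benzyloxy)-3,5-dimethoxyphenyl]-3-(hydroxymethyl)-7-methoxy-2,3-dihydro-1-benzofuran-5-yl trifluoromethanesulfonate
Product: 30 (2R,3S)-2-(4-hydroxy-3,5-dimethoxyphenyl)-3-(hydroxymethyl)-7-methoxy-2,3-dihydro-1-benzofuran-5-yl trifluoromethanesulfonate
Conditions: H2 (1 atm), Pd/C (10 wt % Pd on carbon), EtOAc, rt
Reagents that add atoms: none
Why: Hydrogenolysis of an aryl benzyl ether over Pd/C is fast under neutral conditions in which aryl triflates are not reduced; it is placed here because no alkene is present yet, and the short exposure should spare the cyclic C2–O1 benzylic ether.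

Step 18
Reactants: 30 (2R,3S)-2-(4-hydroxy-3,5-dimethoxyphenyl)-3-(hydroxymethyl)-7-methoxy-2,3-dihydro-1-benzofuran-5-yl trifluoromethanesulfonate
Product: 31 [(2R,3S)-2-(4-acetoxy-3,5-dimethoxyphenyl)-7-methoxy-5-{[(trifluoromethyl)sulfonyl]oxy}-2,3-dihydro-1-benzofuran-3-yl]methyl acetate
Conditions: Ac2O, pyridine, DMAP (cat.), CH2Cl2, rt
Reagents that add atoms: acetic anhydride, CC(=O)OC(C)=O
Why: Acetylation of both hydroxyls; with the ring-C phenol masked, the hot basic Heck medium cannot open ring B through a quinone methide, and all four protecting groups of the coupled product become identical.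

Step 19
Reactants: 31 [(2R,3S)-2-(4-acetoxy-3,5-dimethoxyphenyl)-7-methoxy-5-{[(trifluoromethyl)sulfonyl]oxy}-2,3-dihydro-1-benzofuran-3-yl]methyl acetate; 32 3,5-diacetoxystyrene
Product: 33 5-[(E)-2-{(2R,3S)-2-(4-acetoxy-3,5-dimethoxyphenyl)-3-(acetoxymethyl)-7-methoxy-2,3-dihydro-1-benzofuran-5-yl}ethenyl]-1,3-phenylene diacetate
Conditions: PdCl2(PPh3)2 (5 mol %), LiCl, Et3N, DMF, 100 °C
Reagents that add atoms: none
Why: Heck reaction: oxidative addition of zerovalent palladium into the aryl triflate, syn insertion of the styrene with aryl transfer to the terminal carbon and syn β-hydride elimination give the E-stilbene; chloride keeps the arylpalladium intermediate neutral, which favours terminal arylation.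

Step 20
Reactants: 33 5-[(E)-2-{(2R,3S)-2-(4-acetoxy-3,5-dimethoxyphenyl)-3-(acetoxymethyl)-7-methoxy-2,3-dihydro-1-benzofuran-5-yl}ethenyl]-1,3-phenylene diacetate
Product: 34 Gnetucleistol F, 5-[(E)-2-[(2R,3S)-2-(4-hydroxy-3,5-dimethoxyphenyl)-3-(hydroxymethyl)-7-methoxy-2,3-dihydro-1-benzofuran-5-yl]ethenyl]benzene-1,3-diol
Conditions: K2CO3 (cat.), MeOH, 0 °C → rt, argon, dark; then aq. NH4Cl
Reagents that add atoms: none
Why: Base-catalysed transesterification removes the three aryl acetates and the primary acetate in one step under conditions that touch neither the E-alkene nor the stereocentres, which carry no acidic hydrogen.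

## Compound list

1 | syringaldehyde (4-hydroxy-3,5-dimethoxybenzaldehyde) | COc1cc(C=O)cc(OC)c1O | starting material
2 | 4-(benzyloxy)-3,5-dimethoxybenzaldehyde | COc1cc(C=O)cc(OC)c1OCc1ccccc1 | intermediate
3 | (R)-4-benzyl-1,3-oxazolidin-2-one | O=C1N[C@H](Cc2ccccc2)CO1 | starting material
4 | pent-4-enoyl chloride | C=CCCC(=O)Cl | starting material
5 | (R)-4-benzyl-3-(pent-4-enoyl)-1,3-oxazolidin-2-one | C=CCCC(=O)N1[C@H](Cc2ccccc2)COC1=O | intermediate
6 | (Z)-dibutylboron enolate of 5, (R)-4-benzyl-3-{(1Z)-1-[(dibutylboranyl)oxy]penta-1,4-dien-1-yl}-1,3-oxazolidin-2-one | C=CC/C=C(\OB(CCCC)CCCC)N1[C@H](Cc2ccccc2)COC1=O | intermediate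
7 | (R)-4-benzyl-3-{(2R)-2-[(R)-[4-(benzyloxy)-3,5-dimethoxyphenyl](hydroxy)methyl]pent-4-enoyl}-1,3-oxazolidin-2-one | O=C1OC[C@@H](Cc2ccccc2)N1C(=O)[C@H](CC=C)[C@@H](O)c1cc(OC)c(OCc2ccccc2)c(OC)c1 | intermediate
8 | (1R,2S)-1-[4-(benzyloxy)-3,5-dimethoxyphenyl]-2-(prop-2-en-1-yl)propane-1,3-diol | OC[C@H](CC=C)[C@@H](O)c1cc(OC)c(OCc2ccccc2)c(OC)c1 | intermediate
9 | (1R,2S)-1-[4-(benzyloxy)-3,5-dimethoxyphenyl]-2-{[(tert-butyldimethylsilyl)oxy]methyl}pent-4-en-1-ol | CC(C)(C)[Si](C)(C)OC[C@H](CC=C)[C@@H](O)c1cc(OC)c(OCc2ccccc2)c(OC)c1 | intermediate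
10 | (3S,4R)-4-[4-(benzyloxy)-3,5-dimethoxyphenyl]-3-{[(tert-butyldimethylsilyl)oxy]methyl}-4-hydroxybutanal | CC(C)(C)[Si](C)(C)OC[C@H](CC=O)[C@@H](O)c1cc(OC)c(OCc2ccccc2)c(OC)c1 | intermediate
11 | (4S,5R)-5-[4-(benzyloxy)-3,5-dimethoxyphenyl]-4-{[(tert-butyldimethylsilyl)oxy]methyl}oxolan-2-ol, both anomers at C2 | COc1cc([C@@H]2OC(O)C[C@H]2CO[Si](C)(C)C(C)(C)C)cc(OC)c1OCc1ccccc1 | intermediate
12 | (4S,5R)-5-[4-(benzyloxy)-3,5-dimethoxyphenyl]-4-{[(tert-butyldimethylsilyl)oxy]methyl}oxolan-2-yl methanesulfonate, both anomers | COc1cc([C@@H]2OC(OS(C)(=O)=O)C[C@H]2CO[Si](C)(C)C(C)(C)C)cc(OC)c1OCc1ccccc1 | intermediate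
13 | (2R,3S)-2-[4-(benzyloxy)-3,5-dimethoxyphenyl]-3-{[(tert-butyldimethylsilyl)oxy]methyl}-2,3-dihydrofuran | COc1cc([C@@H]2OC=C[C@H]2CO[Si](C)(C)C(C)(C)C)cc(OC)c1OCc1ccccc1 | intermediate
14 | 1-[(4S,5R)-5-[4-(benzyloxy)-3,5-dimethoxyphenyl]-4-{[(tert-butyldimethylsilyl)oxy]methyl}-4,5-dihydrofuran-3-yl]-2,2,2-trichloroethan-1-one | COc1cc([C@@H]2OC=C(C(=O)C(Cl)(Cl)Cl)[C@H]2CO[Si](C)(C)C(C)(C)C)cc(OC)c1OCc1ccccc1 | intermediate
15 | (4S,5R)-5-[4-(benzyloxy)-3,5-dimethoxyphenyl]-4-{[(tert-butyldimethylsilyl)oxy]methyl}-4,5-dihydrofuran-3-carboxylic acid | COc1cc([C@@H]2OC=C(C(=O)O)[C@H]2CO[Si](C)(C)C(C)(C)C)cc(OC)c1OCc1ccccc1 | intermediate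
16 | (4S,5R)-5-[4-(benzyloxy)-3,5-dimethoxyphenyl]-4-{[(tert-butyldimethylsilyl)oxy]methyl}-4,5-dihydrofuran-3-carbonyl chloride | COc1cc([C@@H]2OC=C(C(=O)Cl)[C@H]2CO[Si](C)(C)C(C)(C)C)cc(OC)c1OCc1ccccc1 | intermediate
17 | 2-diazo-1-[(4S,5R)-5-[4-(benzyloxy)-3,5-dimethoxyphenyl]-4-{[(tert-butyldimethylsilyl)oxy]methyl}-4,5-dihydrofuran-3-yl]ethan-1-one (trans) | COc1cc([C@@H]2OC=C(C(=O)C=[N+]=[N-])[C@H]2CO[Si](C)(C)C(C)(C)C)cc(OC)c1OCc1ccccc1 | intermediate
18 | ethynyltrimethylsilane | C#C[Si](C)(C)C | starting material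
19 | lithium 2-(trimethylsilyl)ethyn-1-olate | [Li+].[O-]C#C[Si](C)(C)C | intermediate
20 | triisopropyl{[(trimethylsilyl)ethynyl]oxy}silane | CC(C)[Si](OC#C[Si](C)(C)C)(C(C)C)C(C)C | intermediate
21 | (ethynyloxy)triisopropylsilane, (triisopropylsilyloxy)acetylene | C#CO[Si](C(C)C)(C(C)C)C(C)C | intermediate
22 | [(4S,5R)-5-[4-(benzyloxy)-3,5-dimethoxyphenyl]-4-{[(tert-butyldimethylsilyl)oxy]methyl}-4,5-dihydrofuran-3-yl]ketene | COc1cc([C@@H]2OC=C(C=C=O)[C@H]2CO[Si](C)(C)C(C)(C)C)cc(OC)c1OCc1ccccc1 | intermediate
23 | 4-[(4S,5R)-5-[4-(benzyloxy)-3,5-dimethoxyphenyl]-4-{[(tert-butyldimethylsilyl)oxy]methyl}-4,5-dihydrofuran-3-yl]-3-[(triisopropylsilyl)oxy]cyclobut-2-en-1-one, mixture at the ring sp3 carbon | COc1cc([C@@H]2OC=C(C3C(=O)C=C3O[Si](C(C)C)(C(C)C)C(C)C)[C@H]2CO[Si](C)(C)C(C)(C)C)cc(OC)c1OCc1ccccc1 | intermediate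
24 | 4-[(4S,5R)-5-[4-(benzyloxy)-3,5-dimethoxyphenyl]-4-{[(tert-butyldimethylsilyl)oxy]methyl}-4,5-dihydrofuran-3-yl]-3-[(triisopropylsilyl)oxy]buta-1,3-dien-1-one, isomer with the ketene carbon and the dihydrofuranyl group cis on C3=C4 | COc1cc([C@@H]2OC=C(\C=C(O[Si](C(C)C)(C(C)C)C(C)C)/C=C=O)[C@H]2CO[Si](C)(C)C(C)(C)C)cc(OC)c1OCc1ccccc1 | intermediate
25 | (2R,3S)-2-[4-(benzyloxy)-3,5-dimethoxyphenyl]-3-{[(tert-butyldimethylsilyl)oxy]methyl}-5-[(triisopropylsilyl)oxy]-2,3-dihydro-1-benzofuran-7(7aH)-one, mixture at C7a | COc1cc([C@@H]2OC3C(=O)C=C(O[Si](C(C)C)(C(C)C)C(C)C)C=C3[C@H]2CO[Si](C)(C)C(C)(C)C)cc(OC)c1OCc1ccccc1 | intermediate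
26 | (2R,3S)-2-[4-(benzyloxy)-3,5-dimethoxyphenyl]-3-{[(tert-butyldimethylsilyl)oxy]methyl}-5-[(triisopropylsilyl)oxy]-2,3-dihydro-1-benzofuran-7-ol (trans) | COc1cc([C@@H]2Oc3c(O)cc(O[Si](C(C)C)(C(C)C)C(C)C)cc3[C@H]2CO[Si](C)(C)C(C)(C)C)cc(OC)c1OCc1ccccc1 | intermediate
27 | {[(2R,3S)-2-[4-(benzyloxy)-3,5-dimethoxyphenyl]-7-methoxy-5-[(triisopropylsilyl)oxy]-2,3-dihydro-1-benzofuran-3-yl]methoxy}(tert-butyl)dimethylsilane | COc1cc([C@@H]2Oc3c(OC)cc(O[Si](C(C)C)(C(C)C)C(C)C)cc3[C@H]2CO[Si](C)(C)C(C)(C)C)cc(OC)c1OCc1ccccc1 | intermediate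
28 | (2R,3S)-2-[4-(benzyloxy)-3,5-dimethoxyphenyl]-3-(hydroxymethyl)-7-methoxy-2,3-dihydro-1-benzofuran-5-ol | COc1cc([C@@H]2Oc3c(OC)cc(O)cc3[C@H]2CO)cc(OC)c1OCc1ccccc1 | intermediate
29 | (2R,3S)-2-[4-(benzyloxy)-3,5-dimethoxyphenyl]-3-(hydroxymethyl)-7-methoxy-2,3-dihydro-1-benzofuran-5-yl trifluoromethanesulfonate | COc1cc([C@@H]2Oc3c(OC)cc(OS(=O)(=O)C(F)(F)F)cc3[C@H]2CO)cc(OC)c1OCc1ccccc1 | intermediate
30 | (2R,3S)-2-(4-hydroxy-3,5-dimethoxyphenyl)-3-(hydroxymethyl)-7-methoxy-2,3-dihydro-1-benzofuran-5-yl trifluoromethanesulfonate | COc1cc([C@@H]2Oc3c(OC)cc(OS(=O)(=O)C(F)(F)F)cc3[C@H]2CO)cc(OC)c1O | intermediate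
31 | [(2R,3S)-2-(4-acetoxy-3,5-dimethoxyphenyl)-7-methoxy-5-{[(trifluoromethyl)sulfonyl]oxy}-2,3-dihydro-1-benzofuran-3-yl]methyl acetate | COc1cc([C@@H]2Oc3c(OC)cc(OS(=O)(=O)C(F)(F)F)cc3[C@H]2COC(C)=O)cc(OC)c1OC(C)=O | intermediate
32 | 3,5-diacetoxystyrene (5-ethenyl-1,3-phenylene diacetate) | CC(=O)Oc1cc(C=C)cc(OC(C)=O)c1 | starting material
33 | 5-[(E)-2-{(2R,3S)-2-(4-acetoxy-3,5-dimethoxyphenyl)-3-(acetoxymethyl)-7-methoxy-2,3-dihydro-1-benzofuran-5-yl}ethenyl]-1,3-phenylene diacetate | COc1cc([C@@H]2Oc3c(OC)cc(/C=C/c4cc(OC(C)=O)cc(OC(C)=O)c4)cc3[C@H]2COC(C)=O)cc(OC)c1OC(C)=O | intermediate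
34 | Gnetucleistol F, 5-[(E)-2-[(2R,3S)-2-(4-hydroxy-3,5-dimethoxyphenyl)-3-(hydroxymethyl)-7-methoxy-2,3-dihydro-1-benzofuran-5-yl]ethenyl]benzene-1,3-diol | COc1cc([C@@H]2Oc3c(OC)cc(/C=C/c4cc(O)cc(O)c4)cc3[C@H]2CO)cc(OC)c1O | target

## Step count and least certain steps

Total step count: 20 steps.
Longest linear sequence: 17 steps, from 1 to 34 (steps 1, 3 to 10 and 13 to 20). The branch from 18 adds steps 11 and 12, and step 2 prepares imide 5.

Step 13 (key step).
- What may go wrong: capture of vinylketene 22 by the terminal siloxyalkyne may be slower than ketene dimerisation or photodecomposition, because 21 is less substituted than the siloxyalkynes usually used and the trialkoxyaryl group absorbs part of the light. The ring opening of 23 may prefer outward rotation of the dihydrofuranyl group, so that the cascade stalls before the six-electron closure. The new phenol may be acylated by ketene intermediates.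
- Fallback (ring A is bought, not built), setting out from 3 and 2: [5-bromo-3-methoxy-2-(methoxymethoxy)phenyl]acetic acid F1 is made from commercial (2-hydroxy-3-methoxyphenyl)acetic acid by bromination para to the hydroxyl and MOM protection. It is attached to 3 through its pivaloyl mixed anhydride with LiCl to give (R)-4-benzyl-3-{[5-bromo-3-methoxy-2-(methoxymethoxy)phenyl]acetyl}-1,3-oxazolidin-2-one F2. A Bu2BOTf aldol with 2, with the same facial sense as step 3, should give the syn adduct (R)-4-benzyl-3-{(2R,3R)-3-[4-(benzyloxy)-3,5-dimethoxyphenyl]-2-[5-bromo-3-methoxy-2-(methoxymethoxy)phenyl]-3-hydroxypropanoyl}-1,3-oxazolidin-2-one F3. LiBH4 gives (1R,2S)-1-[4-(benzyloxy)-3,5-dimethoxyphenyl]-2-[5-bromo-3-methoxy-2-(methoxymethoxy)phenyl]propane-1,3-diol F4. TFA in CH2Cl2 removes the MOM group and ionises the benzylic alcohol, and the phenol closes ring B under thermodynamic control to the trans compound [(2R,3S)-2-[4-(benzyloxy)-3,5-dimethoxyphenyl]-5-bromo-7-methoxy-2,3-dihydro-1-benzofuran-3-yl]methanol F5. Palladium-catalysed hydroxylation (Pd2(dba)3, t-BuXPhos, KOH, dioxane/H2O, 100 °C) converts the C5 bromide into the phenol and comes back to the route at 28.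

Step 11 (with step 12).
- What may go wrong: ynolate 19 may be silylated at carbon instead of oxygen, giving a bis-silylketene. The terminal siloxyalkyne 21 may be lost by isomerisation to a silylketene or by hydrolysis during desilylation and isolation.
- Fallback (a known terminal alkoxyalkyne replaces the siloxyalkyne), setting out from 17: tert-butoxyethyne F6 is prepared from tert-butyl vinyl ether by bromination and double dehydrobromination. Irradiation of 17 with it as in step 13 should give, with the same regiochemistry, (2R,3S)-2-[4-(benzyloxy)-3,5-dimethoxyphenyl]-5-tert-butoxy-3-{[(tert-butyldimethylsilyl)oxy]methyl}-2,3-dihydro-1-benzofuran-7-ol F7. Methylation with MeI and K2CO3 gives tert-butyl{[(2R,3S)-2-[4-(benzyloxy)-3,5-dimethoxyphenyl]-5-tert-butoxy-7-methoxy-2,3-dihydro-1-benzofuran-3-yl]methoxy}dimethylsilane F8. TFA in wet CH2Cl2 at 0 °C cleaves the aryl tert-butyl ether and the silyl ether and comes back to the route at 28.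

Step 10.
- What may go wrong: diazomethane may undergo 1,3-dipolar cycloaddition to the conjugated C=C of 16 or of the product, and the sensitive acid chloride may hydrolyse before acylation.
- Fallback (diazo transfer instead of acylation of diazomethane), setting out from 15: MeLi (2 equiv) in THF gives the methyl ketone 1-[(4S,5R)-5-[4-(benzyloxy)-3,5-dimethoxyphenyl]-4-{[(tert-butyldimethylsilyl)oxy]methyl}-4,5-dihydrofuran-3-yl]ethan-1-one F9. LiN(SiMe3)2 followed by CF3CO2CH2CF3 gives the trifluoroacetylated ketone 1-[(4S,5R)-5-[4-(benzyloxy)-3,5-dimethoxyphenyl]-4-{[(tert-butyldimethylsilyl)oxy]methyl}-4,5-dihydrofuran-3-yl]-4,4,4-trifluorobutane-1,3-dione F10. MsN3, Et3N and H2O in MeCN effect detrifluoroacetylative diazo transfer and come back to the route at 17.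

Step 17.
- What may go wrong: over-reduction, in which hydrogenolysis of the cyclic benzylic C2–O1 bond or of the aryl triflate competes with debenzylation.
- Fallback (the benzyl ether is carried through the coupling and removed without hydrogen), setting out from 29: acetylation gives [(2R,3S)-2-[4-(benzyloxy)-3,5-dimethoxyphenyl]-7-methoxy-5-{[(trifluoromethyl)sulfonyl]oxy}-2,3-dihydro-1-benzofuran-3-yl]methyl acetate F11. Heck coupling with 32 as in step 19 gives 5-[(E)-2-{(2R,3S)-3-(acetoxymethyl)-2-[4-(benzyloxy)-3,5-dimethoxyphenyl]-7-methoxy-2,3-dihydro-1-benzofuran-5-yl}ethenyl]-1,3-phenylene diacetate F12. Methanolysis as in step 20 gives 5-[(E)-2-{(2R,3S)-2-[4-(benzyloxy)-3,5-dimethoxyphenyl]-3-(hydroxymethyl)-7-methoxy-2,3-dihydro-1-benzofuran-5-yl}ethenyl]benzene-1,3-diol F13. BCl3 with pentamethylbenzene in CH2Cl2 at −78 °C removes the benzyl group and comes back to the route at 34. This reserve puts a Lewis acid next to the C2–O1 bond and the stilbene, which is why it is not the first choice.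

## Further compounds

F1 | step 13 | [5-bromo-3-methoxy-2-(methoxymethoxy)phenyl]acetic acid | COCOc1c(OC)cc(Br)cc1CC(=O)O
F2 | step 13 | (R)-4-benzyl-3-{[5-bromo-3-methoxy-2-(methoxymethoxy)phenyl]acetyl}-1,3-oxazolidin-2-one | O=C1OC[C@@H](Cc2ccccc2)N1C(=O)Cc1cc(Br)cc(OC)c1OCOC
F3 | step 13 | (R)-4-benzyl-3-{(2R,3R)-3-[4-(benzyloxy)-3,5-dimethoxyphenyl]-2-[5-bromo-3-methoxy-2-(methoxymethoxy)phenyl]-3-hydroxypropanoyl}-1,3-oxazolidin-2-one | O=C1OC[C@@H](Cc2ccccc2)N1C(=O)[C@H](c1cc(Br)cc(OC)c1OCOC)[C@@H](O)c1cc(OC)c(OCc2ccccc2)c(OC)c1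
F4 | step 13 | (1R,2S)-1-[4-(benzyloxy)-3,5-dimethoxyphenyl]-2-[5-bromo-3-methoxy-2-(methoxymethoxy)phenyl]propane-1,3-diol | OC[C@H](c1cc(Br)cc(OC)c1OCOC)[C@@H](O)c1cc(OC)c(OCc2ccccc2)c(OC)c1
F5 | step 13 | [(2R,3S)-2-[4-(benzyloxy)-3,5-dimethoxyphenyl]-5-bromo-7-methoxy-2,3-dihydro-1-benzofuran-3-yl]methanol | COc1cc([C@@H]2Oc3c(OC)cc(Br)cc3[C@H]2CO)cc(OC)c1OCc1ccccc1
F6 | step 11 | tert-butoxyethyne | C#COC(C)(C)C
F7 | step 11 | (2R,3S)-2-[4-(benzyloxy)-3,5-dimethoxyphenyl]-5-tert-butoxy-3-{[(tert-butyldimethylsilyl)oxy]methyl}-2,3-dihydro-1-benzofuran-7-ol | COc1cc([C@@H]2Oc3c(O)cc(OC(C)(C)C)cc3[C@H]2CO[Si](C)(C)C(C)(C)C)cc(OC)c1OCc1ccccc1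
F8 | step 11 | tert-butyl{[(2R,3S)-2-[4-(benzyloxy)-3,5-dimethoxyphenyl]-5-tert-butoxy-7-methoxy-2,3-dihydro-1-benzofuran-3-yl]methoxy}dimethylsilane | COc1cc([C@@H]2Oc3c(OC)cc(OC(C)(C)C)cc3[C@H]2CO[Si](C)(C)C(C)(C)C)cc(OC)c1OCc1ccccc1
F9 | step 10 | 1-[(4S,5R)-5-[4-(benzyloxy)-3,5-dimethoxyphenyl]-4-{[(tert-butyldimethylsilyl)oxy]methyl}-4,5-dihydrofuran-3-yl]ethan-1-one | COc1cc([C@@H]2OC=C(C(C)=O)[C@H]2CO[Si](C)(C)C(C)(C)C)cc(OC)c1OCc1ccccc1
F10 | step 10 | 1-[(4S,5R)-5-[4-(benzyloxy)-3,5-dimethoxyphenyl]-4-{[(tert-butyldimethylsilyl)oxy]methyl}-4,5-dihydrofuran-3-yl]-4,4,4-trifluorobutane-1,3-dione | COc1cc([C@@H]2OC=C(C(=O)CC(=O)C(F)(F)F)[C@H]2CO[Si](C)(C)C(C)(C)C)cc(OC)c1OCc1ccccc1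
F11 | step 17 | [(2R,3S)-2-[4-(benzyloxy)-3,5-dimethoxyphenyl]-7-methoxy-5-{[(trifluoromethyl)sulfonyl]oxy}-2,3-dihydro-1-benzofuran-3-yl]methyl acetate | COc1cc([C@@H]2Oc3c(OC)cc(OS(=O)(=O)C(F)(F)F)cc3[C@H]2COC(C)=O)cc(OC)c1OCc1ccccc1
F12 | step 17 | 5-[(E)-2-{(2R,3S)-3-(acetoxymethyl)-2-[4-(benzyloxy)-3,5-dimethoxyphenyl]-7-methoxy-2,3-dihydro-1-benzofuran-5-yl}ethenyl]-1,3-phenylene diacetate | COc1cc([C@@H]2Oc3c(OC)cc(/C=C/c4cc(OC(C)=O)cc(OC(C)=O)c4)cc3[C@H]2COC(C)=O)cc(OC)c1OCc1ccccc1
F13 | step 17 | 5-[(E)-2-{(2R,3S)-2-[4-(benzyloxy)-3,5-dimethoxyphenyl]-3-(hydroxymethyl)-7-methoxy-2,3-dihydro-1-benzofuran-5-yl}ethenyl]benzene-1,3-diol | COc1cc([C@@H]2Oc3c(OC)cc(/C=C/c4cc(O)cc(O)c4)cc3[C@H]2CO)cc(OC)c1OCc1ccccc1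
A1 | alternative 1 | (2R)-6-bromo-2-[3,5-dimethoxy-4-(methylsulfonyloxy)phenyl]-8-methoxychroman-4-one | COc1cc([C@H]2CC(=O)c3cc(Br)cc(OC)c3O2)cc(OC)c1OS(C)(=O)=O
A2 | alternative 1 | methyl (2R,3R)-5-bromo-2-[3,5-dimethoxy-4-(methylsulfonyloxy)phenyl]-7-methoxy-2,3-dihydro-1-benzofuran-3-carboxylate (trans) | COc1cc([C@@H]2Oc3c(OC)cc(Br)cc3[C@H]2C(=O)OC)cc(OC)c1OS(C)(=O)=O
A3 | alternative 2 | (1R,2S)-1-[4-(benzyloxy)-3,5-dimethoxyphenyl]-2-{[(tert-butyldimethylsilyl)oxy]methyl}but-3-yn-1-yl 2-(triethylsilyl)ethynyl ether | COc1cc([C@H](OC#C[Si](CC)(CC)CC)[C@@H](C#C)CO[Si](C)(C)C(C)(C)C)cc(OC)c1OCc1ccccc1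
A4 | alternative 2 | 3,3-diethoxyprop-1-yne | C#CC(OCC)OCC
A5 | alternative 2 | tert-butyl{[(2R,3S)-2-[4-(benzyloxy)-3,5-dimethoxyphenyl]-5-(diethoxymethyl)-7-(triethylsilyl)-2,3-dihydro-1-benzofuran-3-yl]methoxy}dimethylsilane | COc1cc([C@@H]2Oc3c([Si](CC)(CC)CC)cc(C(OCC)OCC)cc3[C@H]2CO[Si](C)(C)C(C)(C)C)cc(OC)c1OCc1ccccc1
A6 | alternative 3 | 4-bromo-2-{2-[(tert-butyldimethylsilyl)oxy]-1-(4-methylbenzenesulfonyl)ethyl}-6-methoxyphenol (racemic) | COc1cc(Br)cc(C(CO[Si](C)(C)C(C)(C)C)S(=O)(=O)c2ccc(C)cc2)c1O
A7 | alternative 3 | (2R,5R)-1-[4-(benzyloxy)-3,5-dimethoxybenzyl]-2,5-dimethylthiolan-1-ium trifluoromethanesulfonate | C[C@@H]1CC[C@@H](C)[S+]1Cc1cc(OC)c(OCc2ccccc2)c(OC)c1.[O-]S(=O)(=O)C(F)(F)F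
A8 | alternative 3 | tert-butyl{[(2R,3S)-2-[4-(benzyloxy)-3,5-dimethoxyphenyl]-5-bromo-7-methoxy-2,3-dihydro-1-benzofuran-3-yl]methoxy}dimethylsilane | COc1cc([C@@H]2Oc3c(OC)cc(Br)cc3[C@H]2CO[Si](C)(C)C(C)(C)C)cc(OC)c1OCc1ccccc1
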